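Retrosynthesis (ring numbered C1 = ketone, C2 = carbon bearing the chlorovinyl arm, C3 = methyl-bearing sp2 carbon, C6 = methyl stereocentre): first the two new C–H bonds at C6 and its methyl are removed, giving the 6-methylidene dienone 24. Then the exocyclic CH2 (Mannich/elimination), the ring C2–vinyl bond (Stille), the amide C–N bond, and in the acid C2–C3 (Johnson–Claisen), C4–C5 and C5–C6 (two vinyl Grignard additions) are cut.
Forward: the chain is built linearly from (S)-1,2-epoxyheptane and joined to propargylamine. The alkyne becomes the (Z)-chlorovinylstannane, and the only ring, bought as 3-methylcyclohex-2-en-1-one and iodinated at C2, is attached by Stille coupling. C6 then receives its methylidene carbon; no ring is formed anywhere in the route.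
Stereochemistry: C7 comes unchanged from the epoxide, 4E from the chair Claisen transition state, the E-chloroalkene from syn bis-stannylation followed by two retentive substitutions at tin, and C6 (S) from the enzyme in the last step.
Enabling feature: C6 is α to the C1 ketone and therefore epimerisable, while its dehydro form C6=CH2 is the only carbonyl-conjugated alkene in 24 with an unsubstituted β-carbon, so an ene-reductase can create this centre last, at neutral pH.

Key step: step 14

Assumption: the ene-reductase is specified by family only; the individual enzyme that protonates C6 to give the S configuration is to be fixed by a panel screen, and (S)-1,2-epoxyheptane is taken as purchased in high enantiomeric purity.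

Step 1
Reactants: 1 (S)-1,2-epoxyheptane
Product: 2 (S)-non-1-en-4-ol
Conditions: CH2=CHMgBr, CuI (10 mol %), THF, −30 → 0 °C
Reagents that add atoms: vinylmagnesium bromide, C=C[Mg]Br
Why: Copper-catalysed Grignard opening of a terminal epoxide (SN2 at the unsubstituted carbon); the C–O bond at the stereocentre is not touched, so the S configuration of 1 is carried into C4 of 2.

Step 2
Reactants: 2 (S)-non-1-en-4-ol
Product: 4 (S)-4-methoxynon-1-ene, via sodium alkoxide 3 (not isolated)
Conditions: NaH, THF, 0 °C; then MeI, rt
Reagents that add atoms: iodomethane, CI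
Why: Williamson ether synthesis on a secondary alkoxide with the most reactive alkyl halide; no bond to the stereocentre is broken.

Step 3
Reactants: 4 (S)-4-methoxynon-1-ene
Product: 6 (S)-3-methoxyoctanal, via secondary ozonide 5 (not isolated)
Conditions: O3, CH2Cl2, −78 °C; then PPh3, −78 °C → rt
Reagents that add atoms: ozone, [O-][O+]=O
Why: Ozonolysis of a monosubstituted alkene with reductive work-up; the ether is inert and the β-methoxy aldehyde is taken on crude to forestall loss of methanol.

Step 4
Reactants: 6 (S)-3-methoxyoctanal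
Product: 7 (5S)-5-methoxydec-1-en-3-ol (both C3 epimers)
Conditions: CH2=CHMgBr, THF, −78 → 0 °C
Reagents that add atoms: vinylmagnesium bromide, C=C[Mg]Br
Why: Grignard 1,2-addition to an aldehyde at low temperature outruns enolisation; the new carbinol centre forms without control, which is harmless because this carbon becomes sp2 in step 5.

Step 5
Reactants: 7 (5S)-5-methoxydec-1-en-3-ol
Product: 10 ethyl (4E,7S)-7-methoxydodec-4-enoate, via mixed orthoester 8 (not isolated), via ketene acetal 9 (not isolated)
Conditions: MeC(OEt)3 (excess), EtCO2H (cat.), 140 °C, EtOH distilled off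
Reagents that add atoms: triethyl orthoacetate, CCOC(C)(OCC)OCC
Why: Johnson–Claisen (orthoester Claisen) rearrangement: acid-catalysed exchange and loss of ethanol give the ketene acetal, whose chair [3,3] transition state with the chain pseudo-equatorial delivers the E alkene from either carbinol epimer and forms the C2–C3 bond of the acid.

Step 6
Reactants: 10 ethyl (4E,7S)-7-methoxydodec-4-enoate
Product: 11 (4E,7S)-7-methoxydodec-4-enoic acid
Conditions: LiOH, THF/MeOH/H2O, rt; then 1 M HCl to pH 3
Reagents that add atoms: lithium hydroxide, [Li+].[OH-]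
Why: Ester saponification; the alkene is not conjugated and the methoxy group has no acidic neighbour, so nothing else in 10 responds to hydroxide at room temperature.

Step 7
Reactants: 11 (4E,7S)-7-methoxydodec-4-enoic acid; 12 propargylamine
Product: 14 (4E,7S)-7-methoxy-N-(prop-2-yn-1-yl)dodec-4-enamide, via benzotriazolyl ester 13 (not isolated)
Conditions: N,N'-diisopropylcarbodiimide, HOBt, CH2Cl2, 0 °C → rt
Reagents that add atoms: none
Why: Carbodiimide/HOBt amide coupling through the active ester; the amide is made at this stage so that a free amine is never present next to the enone later on.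

Step 8
Reactants: 14 (4E,7S)-7-methoxy-N-(prop-2-yn-1-yl)dodec-4-enamide
Product: 15 (4E,7S)-N-[(Z)-2,3-bis(trimethylstannyl)prop-2-en-1-yl]-7-methoxydodec-4-enamide
Conditions: Me3SnSnMe3, Pd(PPh3)4 (5 mol %), THF, 65 °C, dark
Reagents that add atoms: hexamethylditin, C[Sn](C)(C)[Sn](C)(C)C
Why: Palladium-catalysed bis-stannylation of a terminal alkyne (oxidative addition of Sn–Sn to zerovalent palladium, syn insertion, reductive elimination) puts both tin atoms on the same side and leaves the 1,2-disubstituted chain alkene alone.

Step 9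
Reactants: 15 (4E,7S)-N-[(Z)-2,3-bis(trimethylstannyl)prop-2-en-1-yl]-7-methoxydodec-4-enamide
Product: 16 (4E,7S)-N-[(Z)-3-chloro-2-(trimethylstannyl)prop-2-en-1-yl]-7-methoxydodec-4-enamide
Conditions: CuCl2 (2.1 equiv), THF, 0 °C → rt
Reagents that add atoms: CuCl2, Cl[Cu]Cl
Why: Chlorodestannylation of an alkenylstannane with CuCl2 proceeds with retention; the terminal stannyl group is the less hindered one, its cleavage places the developing positive charge on the more substituted carbon, and the chlorine introduced deactivates the remaining C–Sn bond, so monochlorination at C3 with Cl cis to the surviving tin is expected.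

Step 10
Reactants: 17 3-methylcyclohex-2-en-1-one
Product: 18 2-iodo-3-methylcyclohex-2-en-1-one
Conditions: I2, pyridine, DMAP (cat.), CH2Cl2, rt
Reagents that add atoms: iodine, II
Why: α-Iodination of an enone by the Baylis–Hillman-type addition–iodination–elimination sequence (the amine adds at C3, the enolate is iodinated at C2, the amine is expelled), slower for a β,β-disubstituted enone but established for this substrate class.

Step 11
Reactants: 16 (4E,7S)-N-[(Z)-3-chloro-2-(trimethylstannyl)prop-2-en-1-yl]-7-methoxydodec-4-enamide; 18 2-iodo-3-methylcyclohex-2-en-1-one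
Product: 19 (4E,7S)-N-[(E)-3-chloro-2-(2-methyl-6-oxocyclohex-1-en-1-yl)prop-2-en-1-yl]-7-methoxydodec-4-enamide
Conditions: PdCl2(PhCN)2 (5 mol %), AsPh3 (10 mol %), CuI (10 mol %), NMP, 50 °C
Reagents that add atoms: none
Why: Stille coupling of an α-iodoenone with an alkenylstannane in the soft-ligand, copper-co-catalysed variant used for hindered partners; zerovalent palladium inserts only into C–I (the alkenyl chloride is inert at this temperature) and both sp2 carbons keep their geometry, so the ring takes the place of tin, cis to chlorine.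

Step 12
Reactants: 19 (4E,7S)-N-[(E)-3-chloro-2-(2-methyl-6-oxocyclohex-1-en-1-yl)prop-2-en-1-yl]-7-methoxydodec-4-enamide; 20 dimethylmethylideneammonium iodide (Eschenmoser's salt)
Product: 22 (4E,7S)-N-[(E)-3-chloro-2-{5-[(dimethylamino)methyl]-2-methyl-6-oxocyclohex-1-en-1-yl}prop-2-en-1-yl]-7-methoxydodec-4-enamide (both C6 epimers), via dilithium amidate enolate 21 (not isolated)
Conditions: LiN(SiMe3)2 (2.2 equiv), THF, −78 °C; then 20 (1.3 equiv), −78 → 0 °C; aqueous work-up
Reagents that add atoms: none
Why: Mannich aminomethylation of a kinetic lithium enolate: the first equivalent of base removes the amide N–H, the second deprotonates C6 (α′) rather than the vinylogous C4/CH3 positions, and the iminium ion is attacked at carbon; the C6 centre formed here is erased again in step 13.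

Step 13
Reactants: 22 (4E,7S)-N-[(E)-3-chloro-2-{5-[(dimethylamino)methyl]-2-methyl-6-oxocyclohex-1-en-1-yl}prop-2-en-1-yl]-7-methoxydodec-4-enamide
Product: 24 (4E,7S)-N-[(E)-3-chloro-2-(2-methyl-5-methylidene-6-oxocyclohex-1-en-1-yl)prop-2-en-1-yl]-7-methoxydodec-4-enamide, via trimethylammonium iodide 23 (not isolated)
Conditions: MeI (excess), CH2Cl2, rt, evaporate; then NaHCO3 (sat. aq.)/CH2Cl2, rt
Reagents that add atoms: none
Why: Exhaustive N-methylation followed by Hofmann-type (E1cB) elimination of the β-ammonio ketone, the standard route to α-methylidene ketones; bicarbonate is chosen so that the exocyclic double bond does not migrate into the ring, which would lead on to the isomeric phenol.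

Step 14
Reactants: 24 (4E,7S)-N-[(E)-3-chloro-2-(2-methyl-5-methylidene-6-oxocyclohex-1-en-1-yl)prop-2-en-1-yl]-7-methoxydodec-4-enamide
Product: 25 (4E,7S)-N-{(E)-3-chloro-2-[(5S)-2,5-dimethyl-6-oxocyclohex-1-en-1-yl]prop-2-en-1-yl}-7-methoxydodec-4-enamide (target)
Conditions: ene-reductase of the Old Yellow Enzyme family (S-selective at C6, from panel screen), NADP+ (cat.), D-glucose, glucose dehydrogenase, KH2PO4/K2HPO4 buffer pH 7.0, 10 vol % DMSO, 30 °C; EtOAc extraction, chromatography on neutral silica
Reagents that add atoms: none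
Why: The C1 carbonyl of 24 is held by the hydrogen-bond donors of the active site above the reduced flavin (regenerated from NADPH, itself recycled by glucose dehydrogenase and glucose); hydride passes from flavin N5 to the exocyclic methylidene carbon and the conserved tyrosine protonates C6 from the opposite face, a net anti addition of H2 that forms the methyl C–H and the C6–H bond. The closest known reaction type is the Old Yellow Enzyme reduction of α-methylidene cycloalkanones and α-methyl cycloalkenones to α-methyl ketones. No ring is closed and no skeletal bond is formed. The one new stereocentre, C6, is controlled by the enzyme: the binding orientation in the pocket decides which face of C6 meets the tyrosine proton, a homologue giving S is selected by screening, and the remote C7 centre has no influence. The step needs site selectivity among four C=C bonds, which the substrate supplies because only C6=CH2 is both conjugated to C1=O and unsubstituted at its β-carbon, whereas C2=C3 is tetrasubstituted, the chlorovinyl group is cross-conjugated and the chain alkene is isolated. Working at pH 7 and 30 °C keeps the new, epimerisable C6 centre and the isomerisation-prone substrate away from base.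

Compound list
1 | (S)-1,2-epoxyheptane | CCCCC[C@H]1CO1 | starting material
2 | (S)-non-1-en-4-ol | CCCCC[C@@H](CC=C)O | intermediate
3 | sodium (S)-non-1-en-4-olate | CCCCC[C@@H](CC=C)[O-].[Na+] | intermediate
4 | (S)-4-methoxynon-1-ene | CCCCC[C@@H](CC=C)OC | intermediate
5 | 3-[(2S)-2-methoxyheptyl]-1,2,4-trioxolane (secondary ozonide, both epimers at the ring carbon) | CCCCC[C@@H](CC1OCOO1)OC | intermediate
6 | (S)-3-methoxyoctanal | CCCCC[C@@H](CC=O)OC | intermediate
7 | (5S)-5-methoxydec-1-en-3-ol (both C3 epimers) | CCCCC[C@@H](CC(O)C=C)OC | intermediate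
8 | (5S)-3-(1,1-diethoxyethoxy)-5-methoxydec-1-ene (mixed orthoester) | CCCCC[C@@H](CC(C=C)OC(C)(OCC)OCC)OC | intermediate
9 | (5S)-3-[(1-ethoxyethenyl)oxy]-5-methoxydec-1-ene (ketene acetal) | CCCCC[C@@H](CC(C=C)OC(=C)OCC)OC | intermediate
10 | ethyl (4E,7S)-7-methoxydodec-4-enoate | CCCCC[C@@H](C/C=C/CCC(=O)OCC)OC | intermediate
11 | (4E,7S)-7-methoxydodec-4-enoic acid | CCCCC[C@@H](C/C=C/CCC(=O)O)OC | intermediate
12 | propargylamine (prop-2-yn-1-amine) | C#CCN | starting material
13 | 1H-benzotriazol-1-yl (4E,7S)-7-methoxydodec-4-enoate | CCCCC[C@@H](C/C=C/CCC(=O)On1nnc2ccccc21)OC | intermediate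
14 | (4E,7S)-7-methoxy-N-(prop-2-yn-1-yl)dodec-4-enamide | CCCCC[C@@H](C/C=C/CCC(=O)NCC#C)OC | intermediate
15 | (4E,7S)-N-[(Z)-2,3-bis(trimethylstannyl)prop-2-en-1-yl]-7-methoxydodec-4-enamide | CCCCC[C@@H](C/C=C/CCC(=O)NC/C(=C/[Sn](C)(C)C)[Sn](C)(C)C)OC | intermediate
16 | (4E,7S)-N-[(Z)-3-chloro-2-(trimethylstannyl)prop-2-en-1-yl]-7-methoxydodec-4-enamide | CCCCC[C@@H](C/C=C/CCC(=O)NC/C(=C/Cl)[Sn](C)(C)C)OC | intermediate
17 | 3-methylcyclohex-2-en-1-one | CC1=CC(=O)CCC1 | starting material
18 | 2-iodo-3-methylcyclohex-2-en-1-one | CC1=C(I)C(=O)CCC1 | intermediate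
19 | (4E,7S)-N-[(E)-3-chloro-2-(2-methyl-6-oxocyclohex-1-en-1-yl)prop-2-en-1-yl]-7-methoxydodec-4-enamide | CCCCC[C@@H](C/C=C/CCC(=O)NC/C(=C/Cl)C1=C(C)CCCC1=O)OC | intermediate
20 | dimethylmethylideneammonium iodide (Eschenmoser's salt) | C[N+](C)=C.[I-] | starting material
21 | dilithium salt of 19 (N-lithio amide, lithium enolate across C1–C6) | CCCCC[C@@H](C/C=C/CCC(=O)[N-]C/C(=C/Cl)C1=C(C)CCC=C1[O-])OC.[Li+].[Li+] | intermediate
22 | (4E,7S)-N-[(E)-3-chloro-2-{5-[(dimethylamino)methyl]-2-methyl-6-oxocyclohex-1-en-1-yl}prop-2-en-1-yl]-7-methoxydodec-4-enamide (both C6 epimers) | CCCCC[C@@H](C/C=C/CCC(=O)NC/C(=C/Cl)C1=C(C)CCC(CN(C)C)C1=O)OC | intermediate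
23 | [(3-{(1E)-1-chloro-3-[(4E,7S)-7-methoxydodec-4-enamido]prop-1-en-2-yl}-4-methyl-2-oxocyclohex-3-en-1-yl)methyl]trimethylammonium iodide | CCCCC[C@@H](C/C=C/CCC(=O)NC/C(=C/Cl)C1=C(C)CCC(C[N+](C)(C)C)C1=O)OC.[I-] | intermediate
24 | (4E,7S)-N-[(E)-3-chloro-2-(2-methyl-5-methylidene-6-oxocyclohex-1-en-1-yl)prop-2-en-1-yl]-7-methoxydodec-4-enamide | CCCCC[C@@H](C/C=C/CCC(=O)NC/C(=C/Cl)C1=C(C)CCC(=C)C1=O)OC | intermediate
25 | (4E,7S)-N-{(E)-3-chloro-2-[(5S)-2,5-dimethyl-6-oxocyclohex-1-en-1-yl]prop-2-en-1-yl}-7-methoxydodec-4-enamide (CNP0332649.2) | CCCCC[C@@H](C/C=C/CCC(=O)NC/C(=C/Cl)C1=C(C)CC[C@H](C)C1=O)OC | target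

Total step count: 14. Longest linear sequence: 13 steps (steps 1–9 and 11–14, from 1); the ring branch is step 10 alone.

Steps most likely to fail

Step 9. The chlorination may fail to distinguish the two C–Sn bonds of 15, run on to double chlorination, or be overtaken by protodestannylation. The fallback sets out from 14 and returns at 19. Pd(PPh3)4-catalysed addition of Me3Si–SnBu3 (THF, 65 °C), which reliably places tin on the internal and silicon on the terminal carbon on the same side, should give (4E,7S)-7-methoxy-N-[(Z)-2-(tributylstannyl)-3-(trimethylsilyl)prop-2-en-1-yl]dodec-4-enamide F1. Copper-assisted Stille coupling of F1 with 18 should give the vinylsilane (4E,7S)-7-methoxy-N-[(E)-2-(2-methyl-6-oxocyclohex-1-en-1-yl)-3-(trimethylsilyl)prop-2-en-1-yl]dodec-4-enamide F2. Iododesilylation with N-iodosuccinimide in (CF3)2CHOH, which goes with retention, should give (4E,7S)-N-[(E)-3-iodo-2-(2-methyl-6-oxocyclohex-1-en-1-yl)prop-2-en-1-yl]-7-methoxydodec-4-enamide F3. Copper-catalysed vinylic halogen exchange (CuI, trans-N,N'-dimethylcyclohexane-1,2-diamine, Me4NCl, EtOH, heat), a Finkelstein-type reaction that also retains geometry, converts F3 into 19, and the route resumes at step 12.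

Step 11. Transmetalation between two fully substituted sp2 carbons may be so slow that protodestannylation, homocoupling or loss of chloride from the β-chloroalkenyl metal intermediate (returning alkyne 14) takes over. The fallback sets out from 16 and returns at 19 by adding the C3 methyl group after the coupling. 16 is coupled under the same catalyst with commercial 2-iodocyclohex-2-en-1-one, whose β-carbon carries only hydrogen, to give (4E,7S)-N-[(E)-3-chloro-2-(6-oxocyclohex-1-en-1-yl)prop-2-en-1-yl]-7-methoxydodec-4-enamide F4. Conjugate addition of Me2CuLi in the presence of Me3SiCl (THF, −78 °C, excess cuprate to allow for the amide N–H) puts the methyl group on C3 and traps the enolate regiospecifically as (4E,7S)-N-[(E)-3-chloro-2-{6-methyl-2-[(trimethylsilyl)oxy]cyclohex-1-en-1-yl}prop-2-en-1-yl]-7-methoxydodec-4-enamide F5. Saegusa–Ito oxidation of F5 with Pd(OAc)2 in MeCN/DMSO restores the C2=C3 double bond and gives 19.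

Step 14. The enzyme may not bind the large lipophilic amide, may protonate C6 with poor facial selectivity, or 24 may isomerise (double-bond migration into the ring, then tautomerisation to the phenol) faster than it is reduced. The fallback moves the same reduction to a small substrate; it sets out from 17 and returns at 25. LiN(iPr)2 and 20 (THF, −78 °C) convert 17 into 6-[(dimethylamino)methyl]-3-methylcyclohex-2-en-1-one F6. MeI gives the ammonium salt [(4-methyl-2-oxocyclohex-3-en-1-yl)methyl]trimethylammonium iodide F7, and NaHCO3 gives 3-methyl-6-methylidenecyclohex-2-en-1-one F8. Ene-reductase reduction with the same cofactor recycling, on a substrate of the size these enzymes routinely accept, gives (S)-3,6-dimethylcyclohex-2-en-1-one F9. Iodination as in step 10 gives (S)-2-iodo-3,6-dimethylcyclohex-2-en-1-one F10, and Stille coupling of F10 with 16 under the conditions of step 11 gives 25 directly. The price is that C6 then passes through pyridine and a warm coupling, so its configurational integrity must be checked after each of these operations.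

Further compounds
F1 | step 9 | (4E,7S)-7-methoxy-N-[(Z)-2-(tributylstannyl)-3-(trimethylsilyl)prop-2-en-1-yl]dodec-4-enamide | CCCCC[C@@H](C/C=C/CCC(=O)NC/C(=C/[Si](C)(C)C)[Sn](CCCC)(CCCC)CCCC)OC
F2 | step 9 | (4E,7S)-7-methoxy-N-[(E)-2-(2-methyl-6-oxocyclohex-1-en-1-yl)-3-(trimethylsilyl)prop-2-en-1-yl]dodec-4-enamide | CCCCC[C@@H](C/C=C/CCC(=O)NC/C(=C/[Si](C)(C)C)C1=C(C)CCCC1=O)OC
F3 | step 9 | (4E,7S)-N-[(E)-3-iodo-2-(2-methyl-6-oxocyclohex-1-en-1-yl)prop-2-en-1-yl]-7-methoxydodec-4-enamide | CCCCC[C@@H](C/C=C/CCC(=O)NC/C(=C/I)C1=C(C)CCCC1=O)OC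
F4 | step 11 | (4E,7S)-N-[(E)-3-chloro-2-(6-oxocyclohex-1-en-1-yl)prop-2-en-1-yl]-7-methoxydodec-4-enamide | CCCCC[C@@H](C/C=C/CCC(=O)NC/C(=C/Cl)C1=CCCCC1=O)OC
F5 | step 11 | (4E,7S)-N-[(E)-3-chloro-2-{6-methyl-2-[(trimethylsilyl)oxy]cyclohex-1-en-1-yl}prop-2-en-1-yl]-7-methoxydodec-4-enamide (both epimers at the ring methyl carbon) | CCCCC[C@@H](C/C=C/CCC(=O)NC/C(=C/Cl)C1=C(O[Si](C)(C)C)CCCC1C)OC
F6 | step 14 | 6-[(dimethylamino)methyl]-3-methylcyclohex-2-en-1-one (racemic) | CC1=CC(=O)C(CN(C)C)CC1
F7 | step 14 | [(4-methyl-2-oxocyclohex-3-en-1-yl)methyl]trimethylammonium iodide | CC1=CC(=O)C(C[N+](C)(C)C)CC1.[I-]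
F8 | step 14 | 3-methyl-6-methylidenecyclohex-2-en-1-one | CC1=CC(=O)C(=C)CC1
F9 | step 14 | (S)-3,6-dimethylcyclohex-2-en-1-one | CC1=CC(=O)[C@@H](C)CC1
F10 | step 14 | (S)-2-iodo-3,6-dimethylcyclohex-2-en-1-one | CC1=C(I)C(=O)[C@@H](C)CC1
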